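At 2.50 h the target and substrate of the dawn run left 10.2% of the charge unaccounted for, and at 20.0 h they left 10.7%. That is close to the 10 mol% loading, so I took the catalyst to sit bound to substrate, as its resting state, even at 0.0088 M.

| flask | substrate | reagent | free catalyst | remark | time |
|---|---|---|---|---|---|
| dawn | 0.0088 M | 1 equiv | 10 mol% | run made earlier |  |
| beta | 0.030 M | 1.00 equiv | 10 mol% |  | 25 h |
| theta | 0.15 M | 1.00 equiv | 10 mol% |  | 25 h |
| alpha | 0.012 M | 1.00 equiv | 10 mol% |  | 25 h |
| epsilon | 0.050 M | 1.00 equiv | 10 mol% |  | 25 h |
| eta | 0.10 M | 1.00 equiv | 10 mol% |  | 25 h |

dawn run (percent of the substrate charged)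

| time / h | target / % | substrate / % |
|---|---|---|
| 2.50 | 2.7 | 87.1 |
| 5.00 | 6.1 | 83.9 |
| 8.00 | 10.2 | 81.4 |
| 10.0 | 12.4 | 76.8 |
| 12.0 | 15.7 | 75.0 |
| 15.0 | 19.0 | 71.1 |
| 20.0 | 24.6 | 64.7 |

(standard deviation of a reading: 0.5 percentage points)

1. all flasks from highest to lowest amount of target, in percent of the substrate charged, at 25 h (beta / theta / alpha / epsilon / eta)
2. the amount of target, in percent of the substrate charged of the flask you put first, at 25 h
3. the amount of target, in percent of the substrate charged of the flask you put last, at 25 h

- the earlier runs were read with a standard deviation of 0.5 percentage points
- no earlier run changes the charge of free catalyst; that part of a forecast is a guess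

**Two extremes.** Suppose the bound catalyst turned over regardless of [reagent]. Target in percent would then not depend on the charge, and the straight line through the last dawn reading gives 30.8% at 25 h. Suppose instead it waited for reagent, a pseudo-first-order loss of reagent. Dividing a flask's fractional rate by that of the dawn run, time drops out and the ratio of charges remains. I therefore defined the clearing constant, the fractional loss of reagent per hour per molar of substrate charged at this loading, 1.60 /M/h, counting the reagent lost as equal to the target made. Target is then one minus the exponential of minus the constant times [substrate] times time: 38.2% for alpha and 99.8% for theta.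

**Choosing between.** The dawn run could not separate these. At 10.0 h the curve gives 13.1% against a reading of 12.4%, with a scatter of 0.5 percentage points. An order in reagent between none and one puts each flask between its two values. The dawn run read target and substrate but never reagent, so my commitment to the first-order end, with theta at more than alpha, was a choice and not a reading.

**Forecast and flask.** The forecast gave alpha > beta > epsilon > eta > theta, from 31% to 28%, holding that “The rate is therefore about zero order in both”. The flasks gave theta > eta > epsilon > beta > alpha, with theta at 97.4% and alpha at 39.0%.

    substrate + free catalyst → catalyst intermediate A (k = 20.0 /M/min)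
    catalyst intermediate A ⇌ catalyst intermediate B (K = 84.0, k = 0.0240 /min)
    reagent + catalyst intermediate B ⇌ catalyst intermediate C (K = 44.0 /M, k = 0.330 /M/min)
    catalyst intermediate C → free catalyst + target (k = 1.90 /min)

**Lower loading.** The neighbouring flask was alpha with 6 mol% of free catalyst instead of 10 mol%, read at the same time. I multiplied the clearing constant by the ratio of loadings, 0.600, and the same expression gave 25.1% of target. That flask held 25.5% of target, with 68.6% of the substrate and 75% of the reagent still unbound, and catalyst intermediate B made up 86.6% of the catalyst charged.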